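**Plan**

- Numbering and feature: tetrahydrofuran O–C1–C2–C3–C4(CH3), C5=C6 enol-lactone alkene, C7=C11 butenolide alkene, C8 acyloxy CH, C9 CH2, C10 C(CH3)OH, C12 lactone C=O, C13 CH2OAc. The carbocycle C1–C10 is ten-membered with ketone-level C6 across from C1, a methyl on C10 and oxygen on C8 (β to C6); this is the imprint of a [3,3] shift of a 2-isopropenylcyclohexanol whose carbinol carbon carries a 2-alkoxyvinyl group.
- Cuts: the C8 ester C–O; the tetrahydrofuran C1–O (with C10–O, from a C1–C10 epoxide); the lactone O–C12 and C7–C11 (butenolide from the C6–C7 enolate and an acetoxypyruvate); then the ten-membered ring by retro-[3,3] (cut C8–C9, rejoin C1–C6); the C6–C7 alkynyl bond; the C1–C6 ene bond, back to (R)-linalool.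
- Ring order forward: cyclohexane (carbonyl-ene), ten-membered carbocycle (oxy-Cope ring expansion), butenolide, tetrahydrofuran; the ester is attached last.
- Stereochemistry: C4 is bought as (R)-linalool. In the chelated ene closure it places the ether oxygen cis to isopropenyl, and the alkyne then adds trans to isopropenyl. Because of that cis relation the enol ether is made Z, so that the chair shift gives 8S. C1 and C10 come from anti opening of the C1–C10 epoxide by the C4 hydroxyl; the glycidate centre comes from (R)-2-methylglycidol.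

Key step: step 9

Remark: bromopyruvic acid and (R)-2-methylglycidol are taken as commercial; PMB stands for 4-methoxybenzyl; atom numbers in the Why lines are those of the target unless a ring position of a cyclohexane is named.

**Step 1**
Reactants: 1 (R)-linalool
Product: 2 (3R)-3-[(4-methoxybenzyl)oxy]-3,7-dimethylocta-1,6-diene
Conditions: NaH, PMBCl, Bu4NI (cat.), DMF, 0 to 40 °C
Reagents that add atoms: 4-methoxybenzyl chloride, COc1ccc(CCl)cc1
Why: Williamson etherification of the tertiary allylic alkoxide leaves the future C4 centre untouched and installs an ether that can chelate in step 4 and cannot migrate to a neighbouring alkoxide in step 9.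

**Step 2**
Reactants: 2 (3R)-3-[(4-methoxybenzyl)oxy]-3,7-dimethylocta-1,6-diene
Product: 4 (3R)-3-[(4-methoxybenzyl)oxy]-3,7-dimethyloct-6-en-1-ol, via alkylborane 3 (not isolated)
Conditions: 9-BBN, THF, 0 °C to rt; then NaOH, H2O2, 0 °C
Reagents that add atoms: hydrogen peroxide, OO
Why: Hydroboration–oxidation with the hindered borane should take the monosubstituted vinyl group in the anti-Markovnikov sense and spare the trisubstituted alkene.

**Step 3**
Reactants: 4 (3R)-3-[(4-methoxybenzyl)oxy]-3,7-dimethyloct-6-en-1-ol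
Product: 5 (3R)-3-[(4-methoxybenzyl)oxy]-3,7-dimethyloct-6-enal
Conditions: Dess–Martin periodinane, pyridine, CH2Cl2, 0 °C
Reagents that add atoms: none
Why: Dess–Martin oxidation under buffered, non-basic conditions should give the β-alkoxy aldehyde without loss of the β-ether.

**Step 4**
Reactants: 5 (3R)-3-[(4-methoxybenzyl)oxy]-3,7-dimethyloct-6-enal
Product: 6 (1R,2R,5R)-5-[(4-methoxybenzyl)oxy]-5-methyl-2-(prop-1-en-2-yl)cyclohexan-1-ol
Conditions: Me2AlCl (2.5 equiv), CH2Cl2, −78 °C
Reagents that add atoms: none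
Why: Intramolecular carbonyl-ene reaction of a citronellal-type aldehyde, in which aluminium held between the formyl and ether oxygens forces both C–O bonds axial in the chair array while methyl and the emerging isopropenyl group stay equatorial, so the new ring centre C2 is set cis to the ether oxygen by the linalool-derived centre (the C1 carbinol centre is removed in step 5).

**Step 5**
Reactants: 6 (1R,2R,5R)-5-[(4-methoxybenzyl)oxy]-5-methyl-2-(prop-1-en-2-yl)cyclohexan-1-ol
Product: 7 (2R,5R)-5-[(4-methoxybenzyl)oxy]-5-methyl-2-(prop-1-en-2-yl)cyclohexan-1-one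
Conditions: Dess–Martin periodinane, pyridine, CH2Cl2, 0 °C
Reagents that add atoms: none
Why: Dess–Martin oxidation is non-basic, so the allylic α-centre should be neither epimerised nor moved into conjugation.

**Step 6**
Reactants: 8 4-methoxybenzyl alcohol; 9 trichloroethylene
Product: 10 1-({[(E)-1,2-dichloroethenyl]oxy}methyl)-4-methoxybenzene
Conditions: KH, THF, 0 °C; then trichloroethylene, −40 °C to rt
Reagents that add atoms: none
Why: The potassium alkoxide replaces one geminal chlorine of trichloroethylene by elimination–addition, the established entry to 1,2-dichlorovinyl ethers as alkynyl ether precursors.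

**Step 7**
Reactants: 10 1-({[(E)-1,2-dichloroethenyl]oxy}methyl)-4-methoxybenzene; 7 (2R,5R)-5-[(4-methoxybenzyl)oxy]-5-methyl-2-(prop-1-en-2-yl)cyclohexan-1-one
Product: 12 (1R,2R,5R)-5-[(4-methoxybenzyl)oxy]-1-{[(4-methoxybenzyl)oxy]ethynyl}-5-methyl-2-(prop-1-en-2-yl)cyclohexan-1-ol, via lithium alkynyl ether 11 (not isolated)
Conditions: n-BuLi (2.2 equiv), THF, −78 to −40 °C; then 7, −78 °C
Reagents that add atoms: none
Why: Dehydrochlorination and chlorine–lithium exchange give the lithium alkoxyacetylide, whose 1,2-addition to the ketone should occur by equatorial attack because the axial C5 ether blocks the axial path, setting the carbinol centre with the alkynyl group trans to isopropenyl.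

**Step 8**
Reactants: 12 (1R,2R,5R)-5-[(4-methoxybenzyl)oxy]-1-{[(4-methoxybenzyl)oxy]ethynyl}-5-methyl-2-(prop-1-en-2-yl)cyclohexan-1-ol
Product: 13 (1R,2R,5R)-5-[(4-methoxybenzyl)oxy]-1-{(Z)-2-[(4-methoxybenzyl)oxy]ethenyl}-5-methyl-2-(prop-1-en-2-yl)cyclohexan-1-ol
Conditions: H2 (1 atm), Pd/CaCO3 poisoned with Pb(OAc)2, quinoline, EtOAc with 1% Et3N, rt
Reagents that add atoms: none
Why: Lindlar semi-hydrogenation adds hydrogen syn to the electron-rich alkoxyalkyne and should give the Z enol ether while the 1,1-disubstituted alkene and the benzylic ethers survive.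

**Step 9**
Reactants: 13 (1R,2R,5R)-5-[(4-methoxybenzyl)oxy]-1-{(Z)-2-[(4-methoxybenzyl)oxy]ethenyl}-5-methyl-2-(prop-1-en-2-yl)cyclohexan-1-ol
Product: 15 {[(1Z,3S,5E,9R)-3,9-bis[(4-methoxybenzyl)oxy]-5,9-dimethylcyclodeca-1,5-dien-1-yl]oxy}trimethylsilane, via potassium enolate 14 (not isolated)
Conditions: KN(SiMe3)2, THF, −20 to 20 °C; then Me3SiCl, Et3N, −78 °C
Reagents that add atoms: chlorotrimethylsilane, C[Si](C)(C)Cl
Why: The potassium alkoxide of 13 undergoes an anionic oxy-Cope rearrangement, a [3,3] shift in which C8–C9 forms while the oxido-weakened C1–C6 bond breaks, and the resulting C6–C7 enolate 14 is silylated on oxygen. The closest known reaction is the rearrangement of trans-1,2-dialkenylcyclohexanolates to (E)-cyclodec-5-enones, an alkoxy-substituted vinyl group being the less common variant. The ten-membered ring is not closed end to end: it arises by four-atom ring expansion of the cyclohexane through a chair array trans-fused to the chair cyclohexane with both alkenyl groups equatorial, which should deliver C1=C10 as E. C8 is the only new stereocentre and is controlled by the enol ether geometry together with the two relay centres (1R,2R in 13, themselves fixed by C4): the Z alkoxy group is axial in the chair, syn to the oxido oxygen, and this gives 8S. The step needs chair over boat and survival of the β-alkoxy enolate: a Z substituent is tolerated even less in a boat, potassium without a crown ether can bridge the oxido oxygen and the ether oxygens on the same face, and in 14 the same chelation holds the C8–O bond near the enolate plane until Me3SiCl traps the enolate at −78 °C.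

**Step 10**
Reactants: 16 3-bromo-2-oxopropanoic acid
Product: 17 prop-2-en-1-yl 3-bromo-2-oxopropanoate
Conditions: allyl alcohol, p-TsOH (cat.), toluene, reflux (Dean–Stark)
Reagents that add atoms: allyl alcohol, C=CCO
Why: Fischer esterification with azeotropic removal of water gives an ester that can later be cleaved without acid or base.

**Step 11**
Reactants: 17 prop-2-en-1-yl 3-bromo-2-oxopropanoate
Product: 18 prop-2-en-1-yl 3-acetoxy-2-oxopropanoate
Conditions: KOAc, acetone, rt
Reagents that add atoms: potassium acetate, CC(=O)[O-].[K+]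
Why: SN2 displacement of an α-bromo ketone by a carboxylate is fast and brings in the C13 acetate at the outset.

**Step 12**
Reactants: 15 {[(1Z,3S,5E,9R)-3,9-bis[(4-methoxybenzyl)oxy]-5,9-dimethylcyclodeca-1,5-dien-1-yl]oxy}trimethylsilane; 18 prop-2-en-1-yl 3-acetoxy-2-oxopropanoate
Product: 20 prop-2-en-1-yl (4R,8S)-13-acetoxy-11-hydroxy-4,8-bis[(4-methoxybenzyl)oxy]-6-oxogermacr-1(10)E-en-12-oate (mixture at C7 and C11), via silyl ether 19 (not isolated)
Conditions: Cu(OTf)2 (10 mol %), THF, −78 °C; then aq. citric acid, 0 °C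
Reagents that add atoms: none
Why: Mukaiyama aldol addition of the regiodefined enol silane to the keto group of an α-keto ester held in two-point fashion by divalent copper should form C7–C11 at low temperature without disturbing the allylic C8 ether, and the two new centres are removed in step 14.

**Step 13**
Reactants: 20 prop-2-en-1-yl (4R,8S)-13-acetoxy-11-hydroxy-4,8-bis[(4-methoxybenzyl)oxy]-6-oxogermacr-1(10)E-en-12-oate
Product: 21 (4R,8S)-13-acetoxy-11-hydroxy-4,8-bis[(4-methoxybenzyl)oxy]-6-oxogermacr-1(10)E-en-12-oic acid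
Conditions: Pd(PPh3)4 (5 mol %), morpholine, THF, 0 °C
Reagents that add atoms: none
Why: Deallylation through a π-allyl complex of zerovalent palladium (Tsuji–Trost type) frees the acid under near-neutral conditions that avoid retro-aldol cleavage, at a stage where the C13 acetate is not yet allylic.

**Step 14**
Reactants: 21 (4R,8S)-13-acetoxy-11-hydroxy-4,8-bis[(4-methoxybenzyl)oxy]-6-oxogermacr-1(10)E-en-12-oic acid
Product: 23 (4R,8S)-13-acetoxy-4,8-bis[(4-methoxybenzyl)oxy]germacra-1(10)E,5E,7(11)-trien-12,6-olide, via lactol diacetate 22 (not isolated)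
Conditions: Ac2O, NaOAc, 70 °C
Reagents that add atoms: none
Why: Dehydrative enol lactonisation of a γ-keto acid, in which acetic anhydride first gives the cyclic pseudo-acid acetate with the C11 hydroxyl acetylated and two losses of acetic acid through the 2-oxofuranylium ion then place C7=C11 and C5=C6, so the lactone closes before the alkene forms, no E/Z question arises at C7=C11, and C5=C6 takes the ring-cis geometry (C4 cis to C7).

**Step 15**
Reactants: 23 (4R,8S)-13-acetoxy-4,8-bis[(4-methoxybenzyl)oxy]germacra-1(10)E,5E,7(11)-trien-12,6-olide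
Product: 24 (4R,8S)-13-acetoxy-4,8-dihydroxygermacra-1(10)E,5E,7(11)-trien-12,6-olide
Conditions: DDQ, CH2Cl2/pH 7 buffer, 0 °C
Reagents that add atoms: none
Why: Oxidative cleavage of both 4-methoxybenzyl ethers by DDQ proceeds at neutral pH and should leave the enol lactone, the allylic acetate and the isolated alkene intact.

**Step 16**
Reactants: 24 (4R,8S)-13-acetoxy-4,8-dihydroxygermacra-1(10)E,5E,7(11)-trien-12,6-olide
Product: 26 (1S,4R,8S,10R)-13-acetoxy-1,4-epoxy-8,10-dihydroxygermacra-5E,7(11)-dien-12,6-olide, via epoxide 25 (not isolated)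
Conditions: mCPBA, CH2Cl2, −10 °C; then PPTS (cat.), rt
Reagents that add atoms: 3-chloroperoxybenzoic acid, OOC(=O)c1cccc(Cl)c1
Why: Prilezhaev epoxidation should take the only electron-rich alkene, C1=C10, from the ring periphery in the conformer that turns the C4 hydroxyl rather than the C4 methyl toward the ring interior, and the C4 hydroxyl then opens the epoxide at C1 with inversion in the 5-exo mode (the mode seen when linalool itself is epoxidised), which sets C1 as S and leaves C10, with retention, as R.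

**Step 17**
Reactants: 27 (R)-2-methylglycidol
Product: 28 (S)-2-methyloxirane-2-carboxylic acid
Conditions: RuCl3 (cat.), NaIO4, MeCN/EtOAc/H2O, 0 °C
Reagents that add atoms: sodium periodate, [Na+].[O-]I(=O)(=O)=O
Why: Ruthenium tetroxide oxidation of a primary epoxy alcohol to the epoxy acid leaves the quaternary epoxide centre untouched (the descriptor changes from R to S only because the priorities change).

**Step 18**
Reactants: 26 (1S,4R,8S,10R)-13-acetoxy-1,4-epoxy-8,10-dihydroxygermacra-5E,7(11)-dien-12,6-olide; 28 (S)-2-methyloxirane-2-carboxylic acid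
Product: 29 (1S,4R,8S,10R)-13-acetoxy-1,4-epoxy-10-hydroxy-8-{[(2S)-2-methyloxirane-2-carbonyl]oxy}germacra-5E,7(11)-dien-12,6-olide (CNP0142137.1)
Conditions: DCC, DMAP (cat.), CH2Cl2, 0 °C to rt
Reagents that add atoms: none
Why: Steglich esterification should acylate the secondary C8 hydroxyl with retention while the tertiary C10 hydroxyl stays free, and neither the C8 centre nor the glycidate centre is touched.

**Compound list**

1 | (R)-linalool | C=C[C@@](O)(C)CCC=C(C)C | starting material
2 | (3R)-3-[(4-methoxybenzyl)oxy]-3,7-dimethylocta-1,6-diene | C=C[C@@](OCc1ccc(OC)cc1)(C)CCC=C(C)C | intermediate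
3 | 9-{(3S)-3-[(4-methoxybenzyl)oxy]-3,7-dimethyloct-6-en-1-yl}-9-borabicyclo[3.3.1]nonane | B1(CC[C@@](OCc2ccc(OC)cc2)(C)CCC=C(C)C)C2CCCC1CCC2 | intermediate
4 | (3R)-3-[(4-methoxybenzyl)oxy]-3,7-dimethyloct-6-en-1-ol | OCC[C@@](OCc1ccc(OC)cc1)(C)CCC=C(C)C | intermediate
5 | (3R)-3-[(4-methoxybenzyl)oxy]-3,7-dimethyloct-6-enal | O=CC[C@@](OCc1ccc(OC)cc1)(C)CCC=C(C)C | intermediate
6 | (1R,2R,5R)-5-[(4-methoxybenzyl)oxy]-5-methyl-2-(prop-1-en-2-yl)cyclohexan-1-ol | O[C@@H]1C[C@](C)(OCc2ccc(OC)cc2)CC[C@@H]1C(C)=C | intermediate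
7 | (2R,5R)-5-[(4-methoxybenzyl)oxy]-5-methyl-2-(prop-1-en-2-yl)cyclohexan-1-one | O=C1C[C@](C)(OCc2ccc(OC)cc2)CC[C@@H]1C(C)=C | intermediate
8 | 4-methoxybenzyl alcohol | COc1ccc(CO)cc1 | starting material
9 | trichloroethylene | ClC=C(Cl)Cl | starting material
10 | 1-({[(E)-1,2-dichloroethenyl]oxy}methyl)-4-methoxybenzene | COc1ccc(CO/C(Cl)=C\Cl)cc1 | intermediate
11 | {[(4-methoxybenzyl)oxy]ethynyl}lithium | [Li]C#COCc1ccc(OC)cc1 | intermediate
12 | (1R,2R,5R)-5-[(4-methoxybenzyl)oxy]-1-{[(4-methoxybenzyl)oxy]ethynyl}-5-methyl-2-(prop-1-en-2-yl)cyclohexan-1-ol | O[C@]1(C#COCc2ccc(OC)cc2)C[C@](C)(OCc2ccc(OC)cc2)CC[C@@H]1C(C)=C | intermediate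
13 | (1R,2R,5R)-5-[(4-methoxybenzyl)oxy]-1-{(Z)-2-[(4-methoxybenzyl)oxy]ethenyl}-5-methyl-2-(prop-1-en-2-yl)cyclohexan-1-ol | O[C@]1(/C=C\OCc2ccc(OC)cc2)C[C@](C)(OCc2ccc(OC)cc2)CC[C@@H]1C(C)=C | intermediate
14 | potassium (1Z,3S,5E,9R)-3,9-bis[(4-methoxybenzyl)oxy]-5,9-dimethylcyclodeca-1,5-dien-1-olate | [K+].[O-]/C1=C\[C@@H](OCc2ccc(OC)cc2)C/C(C)=C/CC[C@@](C)(OCc2ccc(OC)cc2)C1 | intermediate
15 | {[(1Z,3S,5E,9R)-3,9-bis[(4-methoxybenzyl)oxy]-5,9-dimethylcyclodeca-1,5-dien-1-yl]oxy}trimethylsilane | C[Si](C)(C)O/C1=C\[C@@H](OCc2ccc(OC)cc2)C/C(C)=C/CC[C@@](C)(OCc2ccc(OC)cc2)C1 | intermediate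
16 | 3-bromo-2-oxopropanoic acid (bromopyruvic acid) | OC(=O)C(=O)CBr | starting material
17 | prop-2-en-1-yl 3-bromo-2-oxopropanoate | C=CCOC(=O)C(=O)CBr | intermediate
18 | prop-2-en-1-yl 3-acetoxy-2-oxopropanoate | C=CCOC(=O)C(=O)COC(C)=O | intermediate
19 | prop-2-en-1-yl (4R,8S)-13-acetoxy-4,8-bis[(4-methoxybenzyl)oxy]-6-oxo-11-(trimethylsilyloxy)germacr-1(10)E-en-12-oate (mixture at C7 and C11) | O=C1C(C(O[Si](C)(C)C)(COC(C)=O)C(=O)OCC=C)[C@@H](OCc2ccc(OC)cc2)C/C(C)=C/CC[C@@](C)(OCc2ccc(OC)cc2)C1 | intermediate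
20 | prop-2-en-1-yl (4R,8S)-13-acetoxy-11-hydroxy-4,8-bis[(4-methoxybenzyl)oxy]-6-oxogermacr-1(10)E-en-12-oate (mixture at C7 and C11) | O=C1C(C(O)(COC(C)=O)C(=O)OCC=C)[C@@H](OCc2ccc(OC)cc2)C/C(C)=C/CC[C@@](C)(OCc2ccc(OC)cc2)C1 | intermediate
21 | (4R,8S)-13-acetoxy-11-hydroxy-4,8-bis[(4-methoxybenzyl)oxy]-6-oxogermacr-1(10)E-en-12-oic acid (mixture at C7 and C11) | O=C1C(C(O)(COC(C)=O)C(=O)O)[C@@H](OCc2ccc(OC)cc2)C/C(C)=C/CC[C@@](C)(OCc2ccc(OC)cc2)C1 | intermediate
22 | (4R,8S)-6,11,13-triacetoxy-4,8-bis[(4-methoxybenzyl)oxy]germacr-1(10)E-en-12,6-olide (pseudo-acid diacetate, mixture at C6, C7 and C11) | O=C1OC2(OC(C)=O)C[C@](C)(OCc3ccc(OC)cc3)CC/C=C(\C)C[C@H](OCc3ccc(OC)cc3)C2C1(OC(C)=O)COC(C)=O | intermediate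
23 | (4R,8S)-13-acetoxy-4,8-bis[(4-methoxybenzyl)oxy]germacra-1(10)E,5E,7(11)-trien-12,6-olide | CC(=O)OCC1=C2/C(=C\[C@](C)(OCc3ccc(OC)cc3)CC/C=C(\C)C[C@@H]2OCc3ccc(OC)cc3)OC1=O | intermediate
24 | (4R,8S)-13-acetoxy-4,8-dihydroxygermacra-1(10)E,5E,7(11)-trien-12,6-olide | CC(=O)OCC1=C2/C(=C\[C@](C)(O)CC/C=C(\C)C[C@@H]2O)OC1=O | intermediate
25 | (1R,4R,8S,10R)-13-acetoxy-1,10-epoxy-4,8-dihydroxygermacra-5E,7(11)-dien-12,6-olide | CC(=O)OCC1=C2/C(=C\[C@](C)(O)CC[C@H]3O[C@]3(C)C[C@@H]2O)OC1=O | intermediate
26 | (1S,4R,8S,10R)-13-acetoxy-1,4-epoxy-8,10-dihydroxygermacra-5E,7(11)-dien-12,6-olide | CC(=O)OCC1=C2/C(=C\[C@@]3(C)CC[C@H](O3)[C@](C)(O)C[C@@H]2O)OC1=O | intermediate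
27 | (R)-2-methylglycidol [(2R)-(2-methyloxiran-2-yl)methanol] | OC[C@]1(C)CO1 | starting material
28 | (S)-2-methyloxirane-2-carboxylic acid | OC(=O)[C@]1(C)CO1 | intermediate
29 | (1S,4R,8S,10R)-13-acetoxy-1,4-epoxy-10-hydroxy-8-{[(2S)-2-methyloxirane-2-carbonyl]oxy}germacra-5E,7(11)-dien-12,6-olide (CNP0142137.1) | CC(=O)OCC1=C2/C(=C\[C@@]3(C)CC[C@H](O3)[C@](C)(O)C[C@@H]2OC(=O)[C@]2(C)CO2)OC1=O | target

**Step count**

Total: 18 steps. Longest linear sequence: 14 steps (steps 1, 2, 3, 4, 5, 7, 8, 9, 12, 13, 14, 15, 16, 18).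

**Three steps most likely to fail**

Step 9. The potassium enolate may lose the C8 alkoxide by β-elimination before it is silylated, or part of the shift may leak through a boat array because the alkoxy group is axial, which would erode C8. The fallback sets out from 13: a neutral thermal oxy-Cope rearrangement (sealed base-washed tube, xylene with a trace of Et3N, about 200 °C) should give, through the enol and with no enolate present, the ketone (3S,5E,9R)-3,9-bis[(4-methoxybenzyl)oxy]-5,9-dimethylcyclodec-5-en-1-one F1, the chair preference being larger in the neutral shift. Kinetic deprotonation of F1 with LiN(iPr)2 in the presence of Me3SiCl at −78 °C (in situ quench), at the less hindered C7 methylene (C5 is neopentylic), then comes back to the route at 15.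

Step 14. The C11 acetate may be eliminated in the open keto acid before the ring closes, giving an alkylidene acid whose carboxyl is trans to C6 and cannot lactonise, or the tertiary C4 ether may ionise in warm acetic acid. The fallback sets out from 21: the lactone is closed first under neutral conditions with EDC·HCl and Et3N in CH2Cl2 to the hydroxy enol lactone (4R,8S)-13-acetoxy-11-hydroxy-4,8-bis[(4-methoxybenzyl)oxy]germacra-1(10)E,5E-dien-12,6-olide F2, and its tertiary alcohol is then dehydrated toward C7 with Martin sulfurane at 0 °C, which comes back to the route at 23.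

Step 16. The peracid may show poor facial selectivity, so that part of the material is epoxidised on the face from which the C4 hydroxyl cannot reach C1 from the rear; that epoxide would stall or open at C10 to a tetrahydropyran. The fallback sets out from 24: a reagent-controlled Shi epoxidation (the fructose-derived ketone of the enantiomeric series that delivers the (1R,10R) epoxide, Oxone, buffered MeCN/H2O, 0 °C) replaces substrate control for this trisubstituted E alkene and comes back to the route at 25, which closes to 26 with PPTS.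

**Further compounds**

F1 | step 9 | (3S,5E,9R)-3,9-bis[(4-methoxybenzyl)oxy]-5,9-dimethylcyclodec-5-en-1-one | O=C1C[C@@H](OCc2ccc(OC)cc2)C/C(C)=C/CC[C@@](C)(OCc2ccc(OC)cc2)C1
F2 | step 14 | (4R,8S)-13-acetoxy-11-hydroxy-4,8-bis[(4-methoxybenzyl)oxy]germacra-1(10)E,5E-dien-12,6-olide (mixture at C7 and C11) | CC(=O)OCC1(O)C2/C(=C\[C@](C)(OCc3ccc(OC)cc3)CC/C=C(\C)C[C@@H]2OCc3ccc(OC)cc3)OC1=O
F0 | step 16 | none | none
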